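The data are calculated on assumed constants; noise was put on by code.

In a one-step world chains simply rise to a level and stay there, and before repeating this run I want to know whether the earlier readings allow that.

| setting | Saturday's | Sunday's | flask |
|---|---|---|---|
| free monomer | 0.50 M | 0.75 M | 1.0 M |
| initiator | 1 mol% | 1 mol% | 1 mol% |
| remark | run made earlier | run made earlier |  |
| time |  |  | 25 min |

| run | time / min | monomer in chains / % |
|---|---|---|
| Saturday's | 1.00 | 0.7 |
| Saturday's | 2.00 | 0 |
| Saturday's | 3.00 | 1.4 |
| Saturday's | 5.00 | 0 |
| Saturday's | 8.00 | 0 |
| Saturday's | 15.0 | 1.5 |
| Sunday's | 1.00 | 4.8 |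
| Sunday's | 2.00 | 10.8 |
| Sunday's | 3.00 | 10.5 |
| Sunday's | 5.00 | 10.7 |
| Sunday's | 8.00 | 5.8 |
| Sunday's | 15.0 | 0 |

(standard deviation of a reading: 1 percentage point)

1. the best time, 25 min at the latest, for monomer in chains
2. the amount of monomer in chains, in percent of the free monomer charged, at that time



Sunday's reading at 2.00 min puts chains at 10.8% of 0.75 M, which in that one-step world leaves free monomer at 0.669 M, its equilibrium monomer concentration. But Sunday's last reading is 0% at 15.0 min, so that level doesn't last, and I take chains to hold a share of the surplus charge, not all of it.

What share, and surplus over what? Going round again with both runs, the highest readings are 0.00750 M of chains at 0.50 M and 0.0810 M at 0.75 M. Between these two readings chains gain 29.4% of added charge, and the straight line through them reaches zero at 0.474 M. I carry this threshold charge, the charge at which that line of highest readings reaches zero, as a rough reading, since Saturday's 1.5% stands against a scatter of 1 percentage point.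

This flask has 0.526 M above it, so I expect 15.5% of its free monomer charged in chains. Sunday's level lasts from 2.00 min to 5.00 min, so I watch around 3.50 min.

The forecast stands higher than my reckoning, at 30% after 4 min, holding that “the ceiling should therefore be about 33%”.

The flask gives 19.3% at 4.52 min, more than the 15.5% I reckoned, and that is 36.7% of the surplus over the threshold charge.

    free monomer + living end → monomer in chains + living end, rate k1*[living end]*[free monomer] (k = 0.420 M⁻¹ s⁻¹)
    initiator + monomer in chains → spent initiator (k = 0.00140 M⁻¹ s⁻¹)
    2 free monomer → homo dimer (k = 0.00170 M⁻¹ s⁻¹)
    monomer in chains + living end → free monomer + living end, rate k4*[living end] as long as [monomer in chains] is above zero (k = 0.180 s⁻¹)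
    free monomer + initiator → living end + monomer in chains (k = 0.0620 M⁻¹ s⁻¹)

By 2.50 min initiator is down to 0.107% of its charge and living end stands at 0.00998 M; while it stands there free monomer enters chains, chains return to free monomer, and free monomer pairs into homo dimer, which holds 37.9% of the free monomer charged at the best time. With living end still at 0.00999 M after 25.0 min, free monomer has fallen to 20.3%, homo dimer has reached 79.7% and chains have sunk to 0.00899%.

In the same flask at 0.40 M of free monomer, the charge lies 0.0740 M under the threshold charge, so I expect a peak inside the scatter; the computed peak is 0.518%.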